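Ring A is disconnected at C2–C3 and C4–C5 while ring B is still open at C9–C10, so the whole bicyclic core comes from an acyclic farnesyl chain. The key step exploits three features: C2 carries oxygen (oxocarbenium ion from a chiral acetal), C4 is the gem-dimethyl carbon (tertiary cation), and C5=C10 and C8=C9 are the E alkenes of a polyene. A (2-methylprop-1-enyl)silane is inserted between C2 and C5: its silicon-bearing carbon becomes C3 (silicon is the latent 3-hydroxyl), the β-silyl cation at C4 closes ring A, and the cascade closes ring B with trans fusion. The precursor is a homofarnesyl acetate dioxane acetal.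

Key step: step 6

Remark: atom numbers are labdane numbers (ring A: C1–C5 and C10; ring B: C5–C10; side chain C11–C15).
Assumption: the Lewis acid opens the dioxane acetal at the C–O bond next to the axial methyl group with inversion at the acetal carbon, so the (4S,6S)-acetal gives (S)-C2; if the opposite sense were found, (2R,4R)-pentane-2,4-diol would be used.

Step 1
Reactants: 1 (2E,6E)-farnesyl acetate
Product: 2 (2E,6E,10E)-12-hydroxy-3,7,11-trimethyldodeca-2,6,10-trienyl acetate
Conditions: SeO2 (cat.), t-BuOOH, salicylic acid (cat.), CH2Cl2, rt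
Reagents that add atoms: tert-butyl hydroperoxide, CC(C)(C)OO
Why: Catalytic SeO2 allylic oxidation (ene reaction followed by [2,3]-sigmatropic shift) should attack the most electron-rich, least hindered terminal trisubstituted alkene at its E methyl group and give the E allylic alcohol.

Step 2
Reactants: 2 12-hydroxyfarnesyl acetate
Product: 3 (2E,6E,10E)-3,7,11-trimethyl-12-oxododeca-2,6,10-trienyl acetate
Conditions: MnO2, CH2Cl2, rt
Reagents that add atoms: none
Why: Allylic oxidation with MnO2 should stop at the E enal and leave the acetate and the isolated alkenes untouched.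

Step 3
Reactants: 3 12-oxofarnesyl acetate
Product: 4 (2E,6E,10E)-13-methoxy-3,7,11-trimethyltrideca-2,6,10,12-tetraenyl acetate (mixture of 12E and 12Z enol ethers, used as such)
Conditions: Ph3P(CH2OMe)Cl, KN(SiMe3)2, THF, −78 to 0 °C
Reagents that add atoms: (methoxymethyl)triphenylphosphonium chloride, COC[P+](c1ccccc1)(c1ccccc1)c1ccccc1.[Cl-]
Why: Wittig methoxymethylenation should add C2 as an enol ether carbon, the ylide reacting with the aldehyde far faster than with the acetate; the geometry of the new enol ether is irrelevant because step 4 protonates it.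

Step 4
Reactants: 4 methoxy diene; 5 (2S,4S)-pentane-2,4-diol
Product: 6 (2E,6E,10E)-12-[(4S,6S)-4,6-dimethyl-1,3-dioxan-2-yl]-3,7,11-trimethyldodeca-2,6,10-trienyl acetate
Conditions: PPTS (cat.), 4 Å MS, CH2Cl2, 0 °C
Reagents that add atoms: none
Why: Acid-catalysed transacetalisation of the dienol ether: kinetic protonation at C1 should give the β,γ-unsaturated oxocarbenium ion, which the C2-symmetric diol captures as the dioxane with loss of methanol, so that C5=C10 stays E and out of conjugation and no new stereocentre arises.

Step 5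
Reactants: 7 (2-methylprop-1-enyl)magnesium bromide; 8 benzyl(chloro)dimethylsilane
Product: 9 benzyl(dimethyl)(2-methylprop-1-enyl)silane
Conditions: THF, 0 °C to rt
Reagents that add atoms: none
Why: Nucleophilic substitution at silicon by the alkenyl Grignard reagent should give the alkenylsilane.

Step 6
Reactants: 6 chiral dioxane acetal; 9 benzyl(dimethyl)(2-methylprop-1-enyl)silane
Product: 12 bicyclic silyl ether (labda-7,13E-dien-15-yl acetate skeleton with equatorial 2-O-[(2S,4S)-4-hydroxypent-2-yl] and equatorial 3-benzyldimethylsilyl groups), via oxocarbenium ion 10 (not isolated), via β-silyl carbenium ion 11 (not isolated)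
Conditions: TiCl4 (2 equiv), 9 (5 equiv), 2,6-di-tert-butylpyridine, CH2Cl2, −78 °C; then Et3N, MeOH, aq NaHCO3
Reagents that add atoms: none
Why: Proposed new method: TiCl4 ionises acetal 6 at the C–O bond flanked by the axial methyl group to oxocarbenium ion 10, the silicon-bearing carbon C3 of 9 attacks C2 anti to the departing oxygen (Prins-type addition, sets C2), and the tertiary β-silyl carbenium ion 11 at C4 is captured by C5 of the C5=C10 alkene before it loses silicon, after which the C10 cation is captured by C9 and the C8 cation loses H7; the closest known reactions are the chiral-acetal-initiated cation–olefin polycyclisation, the Lewis-acid coupling of acetals with alkenylsilanes (which normally ends in ipso substitution) and the capture of β-silyl cations by internal nucleophiles in allylsilane [3+2] annulations. Ring A closes by 6-endo-trig attack of the alkene on C4 and ring B by 6-endo-trig attack of C9 on C10, both through chair transition states. C5, C10 and C9 follow from antiperiplanar addition across the two E alkenes (trans ring fusion, equatorial side chain), their absolute sense comes from C2, whose ether oxygen stays equatorial to avoid the 1,3-diaxial contact with the C10 methyl group, and C3 is set by attack of C5 anti to silicon (equatorial silicon; this centre is erased in step 8). The step needs capture of 10 by 9 to outrun reactions of the chain alkenes (the nearest one could only close a three- or four-membered ring, and 9 is in excess), ring closure of 11 to outrun desilylation (pre-organised six-ring closure, low temperature, hindered base instead of a nucleophilic one), and proton loss from C7 to give the trisubstituted ring alkene.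

Step 7
Reactants: 12 bicyclic silyl ether
Product: 14 3-hydroxy bicyclic ether (equatorial C3–OH trans to the C2 ether oxygen), via fluorosilane 13 (not isolated)
Conditions: Bu4NF, THF, 0 °C; then H2O2 (30% aq), KHCO3, MeOH, rt
Reagents that add atoms: tetrabutylammonium fluoride, CCCC[N+](CCCC)(CCCC)CCCC.[F-] (fluorine appears only in 13); hydrogen peroxide, OO
Why: Tamao–Fleming oxidation: fluoride should cleave the benzyl–silicon bond and peroxide should then replace silicon by hydroxyl with retention at C3, Peterson elimination being disfavoured because silicon and the C2 ether oxygen are gauche in the rigid ring.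

Step 8
Reactants: 14 3-hydroxy bicyclic ether
Product: 15 3-ketone carrying the 2-O-[(2S)-4-oxopent-2-yl] ether
Conditions: Dess–Martin periodinane, CH2Cl2, rt
Reagents that add atoms: none
Why: Dess–Martin oxidation should convert both secondary alcohols (the hindered C3–OH and the auxiliary hydroxyl) into ketones under neutral conditions, which erases C3 and arms the auxiliary for removal.

Step 9
Reactants: 15 diketone
Product: 16 2-hydroxy-3-oxolabda-7,13E-dien-15-yl acetate (equatorial C2–OH; C5, C9, C10 as in the target)
Conditions: piperidinium acetate (cat.), benzene, 60 °C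
Reagents that add atoms: none
Why: Amine-salt-catalysed retro-oxa-Michael (E1cB) elimination of the β-alkoxy ketone should release the C2 hydroxyl and pent-3-en-2-one, while C2, now alpha to the C3 ketone, stays in its more stable equatorial orientation.

Step 10
Reactants: 16 ketol
Product: 17 2-acetoxy-3-oxolabda-7,13E-dien-15-yl acetate (equatorial C2–OAc)
Conditions: Ac2O, pyridine, DMAP (cat.), 0 °C to rt
Reagents that add atoms: acetic anhydride, CC(=O)OC(C)=O
Why: DMAP-catalysed acylation of the secondary alcohol should give the C2 acetate.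

Step 11
Reactants: 17 acetoxy ketone
Product: 18 target (2-acetoxy-3-hydroxylabda-7,13E-dien-15-yl acetate, axial C3–OH cis to equatorial C2–OAc)
Conditions: LiBH(s-Bu)3, THF, −78 °C; AcOH quench at −78 °C
Reagents that add atoms: none
Why: Ketone reduction under steric approach control: the bulky borohydride should attack the 4,4-dimethyl-3-ketone from the equatorial direction and give the axial C3 alcohol cis to the equatorial C2 acetate, and the cold acidic quench should prevent acetyl migration.

Compound list
1 | (2E,6E)-farnesyl acetate | CC(=O)OC/C=C(\C)CC/C=C(\C)CCC=C(C)C | starting material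
2 | (2E,6E,10E)-12-hydroxy-3,7,11-trimethyldodeca-2,6,10-trienyl acetate | CC(=O)OC/C=C(\C)CC/C=C(\C)CC/C=C(\C)CO | intermediate
3 | (2E,6E,10E)-3,7,11-trimethyl-12-oxododeca-2,6,10-trienyl acetate | CC(=O)OC/C=C(\C)CC/C=C(\C)CC/C=C(\C)C=O | intermediate
4 | (2E,6E,10E)-13-methoxy-3,7,11-trimethyltrideca-2,6,10,12-tetraenyl acetate (12E/12Z mixture) | CC(=O)OC/C=C(\C)CC/C=C(\C)CC/C=C(\C)C=COC | intermediate
5 | (2S,4S)-pentane-2,4-diol | C[C@H](O)C[C@H](C)O | starting material
6 | (2E,6E,10E)-12-[(4S,6S)-4,6-dimethyl-1,3-dioxan-2-yl]-3,7,11-trimethyldodeca-2,6,10-trienyl acetate | C[C@H]1C[C@H](C)OC(C/C(C)=C/CC/C(C)=C/CC/C(C)=C/COC(C)=O)O1 | intermediate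
7 | (2-methylprop-1-enyl)magnesium bromide | CC(C)=C[Mg]Br | starting material
8 | benzyl(chloro)dimethylsilane | C[Si](C)(Cl)Cc1ccccc1 | starting material
9 | benzyl(dimethyl)(2-methylprop-1-enyl)silane | CC(C)=C[Si](C)(C)Cc1ccccc1 | intermediate
10 | ring-opened oxocarbenium ion of 6 (alkoxide oxygen bound to titanium, drawn as zwitterion) | C[C@H]([O-])C[C@H](C)[O+]=CC/C(C)=C/CC/C(C)=C/CC/C(C)=C/COC(C)=O | intermediate (not isolated)
11 | acyclic tertiary β-silyl carbenium ion with the C2–C3 bond formed (drawn as zwitterion) | C[C@H]([O-])C[C@H](C)O[C@@H](C/C(C)=C/CC/C(C)=C/CC/C(C)=C/COC(C)=O)[C@@H]([Si](C)(C)Cc1ccccc1)[C+](C)C | intermediate (not isolated)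
12 | 3-(benzyldimethylsilyl)-2-[(2S,4S)-4-hydroxypent-2-yloxy]labda-7,13E-dien-15-yl acetate (trans-fused; O2 and Si equatorial) | CC(=O)OC/C=C(\C)CC[C@@H]1C(C)=CC[C@@H]2C(C)(C)[C@H]([Si](C)(C)Cc3ccccc3)[C@@H](O[C@@H](C)C[C@H](C)O)C[C@@]12C | intermediate
13 | 3-(fluorodimethylsilyl) analogue of 12 | CC(=O)OC/C=C(\C)CC[C@@H]1C(C)=CC[C@@H]2C(C)(C)[C@H]([Si](C)(C)F)[C@@H](O[C@@H](C)C[C@H](C)O)C[C@@]12C | intermediate (not isolated)
14 | 3-hydroxy-2-[(2S,4S)-4-hydroxypent-2-yloxy]labda-7,13E-dien-15-yl acetate (C3–OH equatorial) | CC(=O)OC/C=C(\C)CC[C@@H]1C(C)=CC[C@@H]2C(C)(C)[C@H](O)[C@@H](O[C@@H](C)C[C@H](C)O)C[C@@]12C | intermediate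
15 | 3-oxo-2-[(2S)-4-oxopent-2-yloxy]labda-7,13E-dien-15-yl acetate | CC(=O)OC/C=C(\C)CC[C@@H]1C(C)=CC[C@@H]2C(C)(C)C(=O)[C@@H](O[C@@H](C)CC(C)=O)C[C@@]12C | intermediate
16 | 2-hydroxy-3-oxolabda-7,13E-dien-15-yl acetate | CC(=O)OC/C=C(\C)CC[C@@H]1C(C)=CC[C@@H]2C(C)(C)C(=O)[C@@H](O)C[C@@]12C | intermediate
17 | 2-acetoxy-3-oxolabda-7,13E-dien-15-yl acetate | CC(=O)OC/C=C(\C)CC[C@@H]1C(C)=CC[C@@H]2C(C)(C)C(=O)[C@@H](OC(C)=O)C[C@@]12C | intermediate
18 | target, 2-acetoxy-3-hydroxylabda-7,13E-dien-15-yl acetate | CC(=O)OC/C=C(\C)CC[C@@H]1C(C)=CC[C@@H]2C(C)(C)[C@@H](O)[C@@H](OC(C)=O)C[C@@]12C | target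

Total step count: 11 (step 5 prepares the C3–C4 reagent). Longest linear sequence: 10 steps (steps 1–4 and 6–11).

Steps most likely to fail

Step 6. The β-silyl cation may lose silicon before ring A closes (ipso substitution), the first bond formation may show low simple diastereoselection at C3 so that part of the material cannot adopt the silicon-equatorial chair, and the last cation may be quenched by chloride or lose a proton toward the exocyclic position. The fallback makes the two bonds in separate, known steps; it sets out from 4 and returns at 17. Enol ether 4 would be hydrolysed under kinetic conditions (oxalic acid, wet THF, 0 °C) to β,γ-unsaturated aldehyde F1. An enantioselective Nozaki–Hiyama–Kishi coupling with 1-bromo-2-methylprop-1-ene (CrCl2, NiCl2 cat., chiral sulfonamide ligand) would form C2–C3 and give (S)-allylic alcohol F2. Hydroxyl-directed epoxidation (VO(acac)2, t-BuOOH), threo-selective because of A(1,3) strain, would give epoxy alcohol F3. Epoxide-initiated cation–olefin bicyclisation (MeAlCl2, CH2Cl2, −78 °C) would form C4–C5 and C9–C10 and give trans-diequatorial diol F4. Acetylation of the less hindered C2 hydroxyl (Ac2O, pyridine, 0 °C) would give monoacetate F5, and Dess–Martin oxidation of its C3 hydroxyl would give 17.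

Step 7. Oxidative cleavage of the hindered C3–Si bond next to the gem-dimethyl carbon may stall after debenzylation, and the fluoride stage may cost the C15 acetate. The fallback changes the silyl group and the oxidation manifold; it sets out from 6 and 7 and returns at 14. Grignard reagent 7 and chlorodimethylphenylsilane would give dimethyl(2-methylprop-1-enyl)phenylsilane F6, which would replace 9 in step 6 and give phenyldimethylsilyl bicyclic ether F7. Oxidation under basic fluoride conditions (t-BuOOH, CsOH·H2O, Bu4NF, DMF, 70 °C), which cleaves the phenyl–silicon bond and also the acetate, would give triol F8. Acetylation of the primary allylic hydroxyl alone (Ac2O, Et3N, CH2Cl2, −20 °C) would give 14.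

Step 11. The axial alkoxide formed next to the acetate may trigger acetyl migration from O2 to O3, or the hydride may attack the acetates. The fallback reverses the order of reduction and acylation; it sets out from 16 and returns at 18. Reduction of ketol 16 with LiBH(s-Bu)3 (THF, −78 °C) would give cis-diol F9 with the axial C3 hydroxyl, and acetylation with one equivalent of Ac2O in pyridine at 0 °C would take the equatorial C2 hydroxyl, the axial C3 hydroxyl being shielded by the gem-dimethyl group, to give 18.

Further compounds
F1 | step 6 | (2E,6E,10E)-3,7,11-trimethyl-13-oxotrideca-2,6,10-trienyl acetate | O=CC/C(C)=C/CC/C(C)=C/CC/C(C)=C/COC(C)=O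
F2 | step 6 | (2E,6E,10E,13S)-13-hydroxy-3,7,11,15-tetramethylhexadeca-2,6,10,14-tetraenyl acetate | CC(C)=C[C@@H](O)C/C(C)=C/CC/C(C)=C/CC/C(C)=C/COC(C)=O
F3 | step 6 | threo-14,15-epoxide of F2 (C13 hydroxyl retained) | CC1(C)O[C@@H]1[C@@H](O)C/C(C)=C/CC/C(C)=C/CC/C(C)=C/COC(C)=O
F4 | step 6 | 2,3-dihydroxylabda-7,13E-dien-15-yl acetate (both hydroxyls equatorial, trans) | CC(=O)OC/C=C(\C)CC[C@@H]1C(C)=CC[C@@H]2C(C)(C)[C@H](O)[C@@H](O)C[C@@]12C
F5 | step 6 | 2-acetoxy-3-hydroxylabda-7,13E-dien-15-yl acetate with equatorial C3–OH (3-epimer of the target) | CC(=O)OC/C=C(\C)CC[C@@H]1C(C)=CC[C@@H]2C(C)(C)[C@H](O)[C@@H](OC(C)=O)C[C@@]12C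
F6 | step 7 | dimethyl(2-methylprop-1-enyl)phenylsilane | CC(C)=C[Si](C)(C)c1ccccc1
F7 | step 7 | 3-(dimethylphenylsilyl) analogue of 12 | CC(=O)OC/C=C(\C)CC[C@@H]1C(C)=CC[C@@H]2C(C)(C)[C@H]([Si](C)(C)c3ccccc3)[C@@H](O[C@@H](C)C[C@H](C)O)C[C@@]12C
F8 | step 7 | 2-[(2S,4S)-4-hydroxypent-2-yloxy]labda-7,13E-diene-3,15-diol (C3–OH equatorial) | OC/C=C(\C)CC[C@@H]1C(C)=CC[C@@H]2C(C)(C)[C@H](O)[C@@H](O[C@@H](C)C[C@H](C)O)C[C@@]12C
F9 | step 11 | 2,3-dihydroxylabda-7,13E-dien-15-yl acetate (cis; C2–OH equatorial, C3–OH axial) | CC(=O)OC/C=C(\C)CC[C@@H]1C(C)=CC[C@@H]2C(C)(C)[C@@H](O)[C@@H](O)C[C@@]12C
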